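## The problem

1. The target is a 2‑aryl‑hepta‑1,5‑dien‑3‑ol ester in quinone form. A 1,4‑benzoquinone (C1′–C6′: chain at C1′, H at C2′, C=O at C3′ and C6′, methyl at C4′, methoxy at C5′) carries the sp2 carbon C2 of a 1,1‑disubstituted alkene; C2 carries the only stereocentre, C3 (S, angeloyloxy), and C3 carries a prenyl arm (C4–C7).
2. Nothing in the molecule can relay chirality to C3, so its configuration must come from a reagent. Its two carbon substituents, an α‑arylvinyl group and an allylic CH2, are both unsaturated and similar in bulk, a poor basis for carbonyl‑face discrimination.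
3. Any precursor with a carbonyl at C3 has a C4 methylene that is both α to C=O and allylic, so it enolises and lets the C5=C6 bond move into conjugation. The matching aldehyde, 4‑methylpent‑3‑enal, has the same weakness.
4. The ring bears substituents on five of six carbons in fixed order, and the chain must sit beside the carbonyl flanked by the methoxy group. Conjugate addition to 2‑methoxy‑3‑methylbenzoquinone would place a substituent at the other free carbon.
5. The quinone (electrophile and oxidant), the angelate (Z→E isomerisation to the tiglate, Michael acceptor) and the allylic C3–O bond will not survive organolithiums, peroxide or Pd(0). The isopropylidene alkene will not survive electrophilic oxidants. The order is therefore skeleton, then ester, then quinone.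
6. The feature that makes the key step possible: C3 is a secondary carbinol carbon bonded to one sp2 carbon (C2) and to the CH2 (C4) of a homoprenyl unit. C3–C7 with its oxygen is the skeleton of 4‑methylpent‑3‑en‑1‑ol, whose O–CH2 can be turned into a configurationally defined carbenoid, and C2, being sp2, can be delivered to it from boron by a 1,2‑shift.
7. A second enabling feature lies in the ring. In the phenol form of the quinone (C3′–OH, C6′–H), C1′ is meta to both ring oxygens and is the only C–H of a 1,2,3‑trisubstituted benzene without an ortho neighbour, and C6′ is para to the phenolic OH.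

## Retrosynthesis

**19 ⇒ 18 (C6′=O cut back to C6′–H, C3′=O to C3′–OH).** The quinone cannot pass through any organometallic or basic step, so it is formed last from phenol 18. The usual alternative, a hydroquinone dimethyl ether opened with Ce(IV), would need a benzene with five different substituents in fixed order, for which no simple precursor exists. 18 is an ordinary 3,5‑dioxygenated 4‑methylphenyl compound. The forward reaction must oxidise a phenol at its para carbon and leave three C=C bonds and the ester alone, which a Teuber oxidation should do.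

**18 ⇒ 17 ⇒ 14 + 15 (aryl O–Si bond, then the acyl C–O bond of the ester).** The angelate is the most fragile group after the quinone, so it is attached to the finished alcohol 14 from angelic acid 15. The phenol stays silylated through the esterification so that only the C3 hydroxyl is acylated. The forward acylation must not isomerise the Z‑enoate; the desilylation must not touch the ester.

**14 ⇒ 13 (C3–O replaced by C3–B).** A C–B bond at C3 is what a 1,2‑metallate shift delivers, and its oxidation is stereoretentive. This keeps C3 away from the carbonyl oxidation level, so the C4 methylene is never activated. The precursor is no simpler in atoms, but it opens the next cut.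

**13 ⇒ 8 + 10 (the C2–C3 bond; key step).** The bond is formed by shifting the α‑arylvinyl group of boronate 8 from boron onto the lithiated O–CH carbon of the 2,4,6‑triisopropylbenzoate 10. Against the neighbouring polar cut (vinyl metal plus aldehyde), this sets C3 by an enantiotopic deprotonation followed by two stereospecific events, independent of the bulk of the two carbon groups. 8 and 10 are achiral and each is one or three steps from a purchasable compound. The forward reaction must deprotonate α to oxygen in preference to the allylic C–H and must transfer carbon rather than a pinacol oxygen.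

**8 ⇒ 3 + 4 (the C1′–C2 bond; C2 and C1 come from the epoxysilane).** A vinylidene insertion into the aryl–boron bond of 3 with lithiated trimethyl(oxiranyl)silane (from 4) gives the 1,1‑disubstituted alkenylboronate in one step. The neighbouring cut, a cross‑coupling of 3 with a 1‑halovinyl boron reagent followed by ligand exchange, costs two steps. The forward reaction must eliminate silicon–oxygen rather than boron–oxygen from the intermediate alkoxide.

**3 ⇒ 2 ⇒ 1 (C1′–B from C1′–H; O–Si) and 10 ⇒ 9 (ester).** The aryl boronate comes from sterically controlled C–H borylation of the silyl ether 2 of 3‑methoxy‑2‑methylphenol 1; no halogenated arene is needed. 10 is the hindered benzoate of 4‑methylpent‑3‑en‑1‑ol 9.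

## Roads not taken

**Alternative 1:** the most obvious route cuts C2–C3 in the polar sense. The α‑arylvinyl bromide A1 would be metalated and added to 4‑methylpent‑3‑enal A2 under a chiral ligand (asymmetric alkenylzinc addition or asymmetric Nozaki–Hiyama–Kishi coupling) to give 14.
- A2 is a β,γ‑unsaturated, unbranched, enolisable aldehyde that conjugates and self‑condenses; it would have to be made and used at once.
- Ligand‑controlled alkenylations discriminate aldehyde faces best for aryl or α‑branched aldehydes, not for this type.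
- A1 needs the same aryl piece plus a halogen handle, so nothing is saved.
- The chosen plan never has a carbonyl at C3 and takes its stereocontrol from a deprotonation, not from facial selection.

**Alternative 2:** cut the C1′–C2 bond. Boronate 3 would be joined to the enantioenriched propargylic alcohol A3 by Markovnikov hydroarylation of the terminal alkyne; A3 would come from ynone A4 by asymmetric transfer hydrogenation.
- A4 again puts a carbonyl at C3 beside the doubly activated C4 methylene.
- The hydroarylation must be won for the branched (α) regiochemistry on a free propargylic alcohol, since a propargylic ester would ionise with Pd(0).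
- The stereocentre is bought in a separate three‑ to four‑step sequence, whereas 10 is one step from 9.

**Alternative 3:** cut C3–C4 by a [2,3]‑Wittig rearrangement. The bis‑allylic ether A5 would be deprotonated at its O–CH2 and rearranged onto the 1,1‑dimethylallyl group to give the skeleton of 14 in one step.
- Absolute control would require a chiral base acting on a mesomeric, configurationally labile 2‑arylallyl anion, where induction is substrate dependent.
- The tertiary allylic ether A5 is awkward to prepare (SN2′ and elimination compete).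
- [1,2]‑ and [1,4]‑shifts compete with the [2,3]‑shift.
- The chosen plan uses the same idea of an O–CH carbanion, but on a localised, configurationally stable α‑oxyalkyllithium.

Key step: step 5

Assumption: (+)‑sparteine is taken to induce the mirror‑image sense of the (−)‑sparteine series on a primary alkyl 2,4,6‑triisopropylbenzoate (removal of the pro‑R hydrogen); compounds 1, 4, 9 and 15 are taken as purchasable (1 is otherwise one monomethylation from 2‑methylresorcinol).

## Route

Step 1
Reactants: 1 3‑methoxy‑2‑methylphenol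
Product: 2 triisopropyl(3‑methoxy‑2‑methylphenoxy)silane
Conditions: TIPSCl, imidazole, DMF, rt
Reagents that add atoms: chlorotriisopropylsilane, CC(C)[Si](Cl)(C(C)C)C(C)C
Why: Standard silylation of a phenol; the bulky, base‑stable TIPS ether masks the future C3′ oxygen through the organolithium steps and shields its ortho C–H in step 2.

Step 2
Reactants: 2 triisopropyl(3‑methoxy‑2‑methylphenoxy)silane
Product: 3 2‑[3‑methoxy‑4‑methyl‑5‑(triisopropylsilyloxy)phenyl]‑4,4,5,5‑tetramethyl‑1,3,2‑dioxaborolane
Conditions: [Ir(OMe)(cod)]2 (cat.), dtbpy (cat.), B2pin2, THF, 80 °C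
Reagents that add atoms: bis(pinacolato)diboron, CC1(C)OB(OC1(C)C)B1OC(C)(C)C(C)(C)O1
Why: Iridium‑catalysed C–H borylation is sterically governed; C5 of 2 (the future C1′) is the only ring C–H without an ortho substituent, so boron should enter there.

Step 3
Reactants: 3 2‑[3‑methoxy‑4‑methyl‑5‑(triisopropylsilyloxy)phenyl]‑4,4,5,5‑tetramethyl‑1,3,2‑dioxaborolane; 4 trimethyl(oxiran‑2‑yl)silane
Product: 8 2‑{1‑[3‑methoxy‑4‑methyl‑5‑(triisopropylsilyloxy)phenyl]ethenyl}‑4,4,5,5‑tetramethyl‑1,3,2‑dioxaborolane, via lithiated epoxysilane 5 (not isolated), via boronate complex 6 (not isolated), via lithium beta‑silyl alkoxide 7 (not isolated)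
Conditions: 4, s‑BuLi, TMEDA, Et2O, −110 °C; then 3, −110 °C → rt
Reagents that add atoms: none
Why: Vinylidene homologation of a boronic ester: 5 adds to boron (6), the aryl group shifts to carbon with opening of the epoxide (7), and Peterson elimination of lithium trimethylsilanolate leaves the alkenylboronate 8. The reaction type is established for aryl pinacol boronates that are not electron‑poor, and this aryl group is close to electronically neutral.

Step 4
Reactants: 9 4‑methylpent‑3‑en‑1‑ol
Product: 10 4‑methylpent‑3‑en‑1‑yl 2,4,6‑triisopropylbenzoate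
Conditions: 2,4,6‑triisopropylbenzoic acid, PPh3, DIAD, THF, 0 °C → rt
Reagents that add atoms: 2,4,6‑triisopropylbenzoic acid, CC(C)c1cc(C(C)C)c(C(=O)O)c(C(C)C)c1
Why: Mitsunobu esterification of a primary alcohol; the chain oxygen of 10 comes from the acid and that of 9 leaves with phosphorus. The hindered benzoate directs the α‑lithiation and is the leaving group of step 5, and its bulk keeps s‑BuLi off the carbonyl.

Step 5
Reactants: 10 4‑methylpent‑3‑en‑1‑yl 2,4,6‑triisopropylbenzoate; 8 2‑{1‑[3‑methoxy‑4‑methyl‑5‑(triisopropylsilyloxy)phenyl]ethenyl}‑4,4,5,5‑tetramethyl‑1,3,2‑dioxaborolane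
Product: 13 2‑{(3S)‑2‑[3‑methoxy‑4‑methyl‑5‑(triisopropylsilyloxy)phenyl]‑6‑methylhepta‑1,5‑dien‑3‑yl}‑4,4,5,5‑tetramethyl‑1,3,2‑dioxaborolane, via lithiated benzoate 11 (not isolated), via boronate complex 12 (not isolated)
Conditions: 10, (+)‑sparteine, s‑BuLi, Et2O, −78 °C, 5 h; then 8, −78 °C, 2 h; then reflux
Reagents that add atoms: none
Why: s‑BuLi·(+)‑sparteine should remove the pro‑R hydrogen of the O–CH2 group of 10, the ester carbonyl holding the base next to that CH2 so that the allylic C–H bonds further along are not touched, and the resulting (R)‑α‑lithio ester 11 is configurationally stable at −78 °C. Boronate 8 should add to 11 with retention at carbon to give ate complex 12. On warming, the α‑arylvinyl group shifts from boron to carbon anti‑periplanar to the departing triisopropylbenzoate, which inverts the carbon and gives the (S)‑allylic boronic ester 13 with the new C2–C3 bond. The closest known reaction type is the lithiation–borylation (Matteson‑type 1,2‑metallate rearrangement) of sparteine‑lithiated primary carbamates and triisopropylbenzoates with alkenyl pinacol boronates. No ring is closed. The C3 stereocentre is controlled by the chiral diamine in the deprotonation alone; borylation (retention) and the 1,2‑shift (inversion) are stereospecific, so the outcome does not depend on the relative bulk of the two carbon substituents. The step needs migration of carbon rather than a pinacol oxygen and no second insertion: the sp2 carbon is the best migrating group on boron, the hindered benzoate is a good enough leaving group that no Lewis acid should be needed, and surplus 11 should decompose on warming before 13 has formed. The silyl ether, the methoxy group and the isopropylidene alkene should be inert to these conditions.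

Step 6
Reactants: 13 2‑{(3S)‑2‑[3‑methoxy‑4‑methyl‑5‑(triisopropylsilyloxy)phenyl]‑6‑methylhepta‑1,5‑dien‑3‑yl}‑4,4,5,5‑tetramethyl‑1,3,2‑dioxaborolane
Product: 14 (3S)‑2‑[3‑methoxy‑4‑methyl‑5‑(triisopropylsilyloxy)phenyl]‑6‑methylhepta‑1,5‑dien‑3‑ol
Conditions: NaBO3·4H2O, THF/H2O, rt (crude 13 used at once)
Reagents that add atoms: sodium perborate, [Na+].[O-]OB=O
Why: Perborate oxidation of a C–B bond proceeds by 1,2‑shift of carbon from boron to oxygen with retention and without allylic transposition. The nearly neutral medium spares the aryl silyl ether, and immediate use of 13 forestalls a 1,3‑boryl shift.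

Step 7
Reactants: 14 (3S)‑2‑[3‑methoxy‑4‑methyl‑5‑(triisopropylsilyloxy)phenyl]‑6‑methylhepta‑1,5‑dien‑3‑ol; 15 angelic acid [(2Z)‑2‑methylbut‑2‑enoic acid]
Product: 17 (3S)‑2‑[3‑methoxy‑4‑methyl‑5‑(triisopropylsilyloxy)phenyl]‑6‑methylhepta‑1,5‑dien‑3‑yl (2Z)‑2‑methylbut‑2‑enoate, via mixed anhydride 16 (not isolated)
Conditions: 15, 2,4,6‑trichlorobenzoyl chloride, Et3N, toluene, rt; then 14, 80 °C (no DMAP)
Reagents that add atoms: none
Why: Yamaguchi esterification through the preformed mixed anhydride 16. Without a nucleophilic catalyst the Z geometry should be kept, since isomerisation to the tiglate runs through reversible conjugate addition. C3 is untouched because only the acyl–O bond is formed.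

Step 8
Reactants: 17 (3S)‑2‑[3‑methoxy‑4‑methyl‑5‑(triisopropylsilyloxy)phenyl]‑6‑methylhepta‑1,5‑dien‑3‑yl (2Z)‑2‑methylbut‑2‑enoate
Product: 18 (3S)‑2‑(3‑hydroxy‑5‑methoxy‑4‑methylphenyl)‑6‑methylhepta‑1,5‑dien‑3‑yl (2Z)‑2‑methylbut‑2‑enoate
Conditions: TBAF, AcOH, THF, 0 °C
Reagents that add atoms: none
Why: Fluoride cleaves the aryl O–Si bond; acetic acid buffers fluoride and phenoxide so that the angelate should neither isomerise nor be cleaved.

Step 9
Reactants: 18 (3S)‑2‑(3‑hydroxy‑5‑methoxy‑4‑methylphenyl)‑6‑methylhepta‑1,5‑dien‑3‑yl (2Z)‑2‑methylbut‑2‑enoate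
Product: 19 (3S)‑2‑(5‑methoxy‑4‑methyl‑3,6‑dioxocyclohexa‑1,4‑dien‑1‑yl)‑6‑methylhepta‑1,5‑dien‑3‑yl (2Z)‑2‑methylbut‑2‑enoate (CNP0232608.2)
Conditions: Fremy's salt, KH2PO4 buffer, acetone/H2O, 0 °C → rt
Reagents that add atoms: potassium nitrosodisulfonate, [K+].[K+].[O]N(S(=O)(=O)[O-])S(=O)(=O)[O-]
Why: Teuber oxidation: the nitroxide abstracts the phenolic hydrogen, a second equivalent couples at the para carbon C6′ (the ortho carbon C4′ is blocked by methyl), and loss of imidodisulfonate gives the p‑quinone. The one‑electron oxidant should not attack the alkenes or the enoate, and the medium is near neutral.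

## Compound list

1 | 3‑methoxy‑2‑methylphenol | COc1cccc(O)c1C | starting material
2 | triisopropyl(3‑methoxy‑2‑methylphenoxy)silane | COc1cccc(O[Si](C(C)C)(C(C)C)C(C)C)c1C | intermediate
3 | 2‑[3‑methoxy‑4‑methyl‑5‑(triisopropylsilyloxy)phenyl]‑4,4,5,5‑tetramethyl‑1,3,2‑dioxaborolane | COc1cc(B2OC(C)(C)C(C)(C)O2)cc(O[Si](C(C)C)(C(C)C)C(C)C)c1C | intermediate
4 | trimethyl(oxiran‑2‑yl)silane (racemic) | C[Si](C)(C)C1CO1 | starting material
5 | 2‑lithio‑2‑(trimethylsilyl)oxirane | [Li]C1([Si](C)(C)C)CO1 | intermediate
6 | lithium [3‑methoxy‑4‑methyl‑5‑(triisopropylsilyloxy)phenyl](pinacolato)[2‑(trimethylsilyl)oxiran‑2‑yl]borate | [Li+].C[Si](C)(C)C1(CO1)[B-]1(OC(C)(C)C(C)(C)O1)c1cc(OC)c(C)c(O[Si](C(C)C)(C(C)C)C(C)C)c1 | intermediate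
7 | lithium 2‑[3‑methoxy‑4‑methyl‑5‑(triisopropylsilyloxy)phenyl]‑2‑(4,4,5,5‑tetramethyl‑1,3,2‑dioxaborolan‑2‑yl)‑2‑(trimethylsilyl)ethan‑1‑olate | [Li+].[O-]CC([Si](C)(C)C)(B1OC(C)(C)C(C)(C)O1)c1cc(OC)c(C)c(O[Si](C(C)C)(C(C)C)C(C)C)c1 | intermediate
8 | 2‑{1‑[3‑methoxy‑4‑methyl‑5‑(triisopropylsilyloxy)phenyl]ethenyl}‑4,4,5,5‑tetramethyl‑1,3,2‑dioxaborolane | C=C(B1OC(C)(C)C(C)(C)O1)c1cc(OC)c(C)c(O[Si](C(C)C)(C(C)C)C(C)C)c1 | intermediate
9 | 4‑methylpent‑3‑en‑1‑ol | CC(C)=CCCO | starting material
10 | 4‑methylpent‑3‑en‑1‑yl 2,4,6‑triisopropylbenzoate | CC(C)=CCCOC(=O)c1c(C(C)C)cc(C(C)C)cc1C(C)C | intermediate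
11 | (1R)‑1‑lithio‑4‑methylpent‑3‑en‑1‑yl 2,4,6‑triisopropylbenzoate ((+)‑sparteine complex) | [Li][C@H](CC=C(C)C)OC(=O)c1c(C(C)C)cc(C(C)C)cc1C(C)C | intermediate
12 | lithium {1‑[3‑methoxy‑4‑methyl‑5‑(triisopropylsilyloxy)phenyl]ethenyl}(pinacolato)[(1R)‑4‑methyl‑1‑(2,4,6‑triisopropylbenzoyloxy)pent‑3‑en‑1‑yl]borate | [Li+].C=C(c1cc(OC)c(C)c(O[Si](C(C)C)(C(C)C)C(C)C)c1)[B-]1(OC(C)(C)C(C)(C)O1)[C@H](CC=C(C)C)OC(=O)c1c(C(C)C)cc(C(C)C)cc1C(C)C | intermediate
13 | 2‑{(3S)‑2‑[3‑methoxy‑4‑methyl‑5‑(triisopropylsilyloxy)phenyl]‑6‑methylhepta‑1,5‑dien‑3‑yl}‑4,4,5,5‑tetramethyl‑1,3,2‑dioxaborolane | C=C(c1cc(OC)c(C)c(O[Si](C(C)C)(C(C)C)C(C)C)c1)[C@H](CC=C(C)C)B1OC(C)(C)C(C)(C)O1 | intermediate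
14 | (3S)‑2‑[3‑methoxy‑4‑methyl‑5‑(triisopropylsilyloxy)phenyl]‑6‑methylhepta‑1,5‑dien‑3‑ol | C=C(c1cc(OC)c(C)c(O[Si](C(C)C)(C(C)C)C(C)C)c1)[C@H](CC=C(C)C)O | intermediate
15 | angelic acid, (2Z)‑2‑methylbut‑2‑enoic acid | C/C=C(/C)C(=O)O | starting material
16 | (2Z)‑2‑methylbut‑2‑enoic 2,4,6‑trichlorobenzoic anhydride | C/C=C(/C)C(=O)OC(=O)c1c(Cl)cc(Cl)cc1Cl | intermediate
17 | (3S)‑2‑[3‑methoxy‑4‑methyl‑5‑(triisopropylsilyloxy)phenyl]‑6‑methylhepta‑1,5‑dien‑3‑yl (2Z)‑2‑methylbut‑2‑enoate | C=C(c1cc(OC)c(C)c(O[Si](C(C)C)(C(C)C)C(C)C)c1)[C@H](CC=C(C)C)OC(=O)/C(C)=C\C | intermediate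
18 | (3S)‑2‑(3‑hydroxy‑5‑methoxy‑4‑methylphenyl)‑6‑methylhepta‑1,5‑dien‑3‑yl (2Z)‑2‑methylbut‑2‑enoate | C=C(c1cc(OC)c(C)c(O)c1)[C@H](CC=C(C)C)OC(=O)/C(C)=C\C | intermediate
19 | (3S)‑2‑(5‑methoxy‑4‑methyl‑3,6‑dioxocyclohexa‑1,4‑dien‑1‑yl)‑6‑methylhepta‑1,5‑dien‑3‑yl (2Z)‑2‑methylbut‑2‑enoate | C=C(C1=CC(=O)C(C)=C(OC)C1=O)[C@H](CC=C(C)C)OC(=O)/C(C)=C\C | target

## Step count and risk

Total steps: 9. Longest linear sequence: 8 (steps 1, 2, 3, 5, 6, 7, 8, 9); step 4 is the one‑step side branch.

**Step 5 (key step).** Three processes could fail: the α‑lithiation could be incomplete or accompanied by deprotonation at the allylic C–H; the hindered α‑arylvinyl boronate could add slowly to the carbenoid so that the lithiated ester decomposes first; or the 1,2‑shift could be sluggish and erode the enantiomeric purity through reversal of ate‑complex formation. The fallback leaves boron chemistry for the C2–C3 bond; it sets out from 8 and returns at 14. Oxidative cleavage of the pinacol ester (NaIO4, NH4OAc, aqueous acetone) would give {1‑[3‑methoxy‑4‑methyl‑5‑(triisopropylsilyloxy)phenyl]ethenyl}boronic acid F1. Liebeskind–Srogl coupling of it with S‑phenyl 4‑methylpent‑3‑enethioate F2 (from 4‑methylpent‑3‑enoic acid and thiophenol) under neutral Pd(0)/copper(I) thiophene‑2‑carboxylate conditions would give 2‑[3‑methoxy‑4‑methyl‑5‑(triisopropylsilyloxy)phenyl]‑6‑methylhepta‑1,5‑dien‑3‑one F3 without a base that could move the C5=C6 bond. Corey–Bakshi–Shibata reduction with the (R)‑oxazaborolidine and catecholborane at low temperature, the α‑arylvinyl group acting as the large substituent, should then give 14.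

**Step 3.** The intermediate alkoxide 7 could eliminate in the wrong sense (loss of boron–oxygen instead of silicon–oxygen, giving the vinylsilane), because the aryl group is only neutral and not clearly electron‑rich; protodeboronation of the ate complex is a second loss channel. The fallback sets out from 3 and returns at 8. Suzuki–Miyaura coupling of 3 with commercially available (1‑bromoethenyl)boronic acid MIDA ester under anhydrous conditions, where the sp3‑hybridised boron does not transmetalate, would give 1‑[3‑methoxy‑4‑methyl‑5‑(triisopropylsilyloxy)phenyl]ethenylboronic acid MIDA ester F4. Exchange of the MIDA ligand for pinacol (pinacol, NaHCO3, MeOH) should then give 8.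

**Step 7.** The angeloyl group could isomerise to the tigloyl group during activation or heating, through reversible conjugate addition of amine or carboxylate, and acylation of the hindered allylic alcohol could be slow enough to make this worse. The fallback builds the Z‑alkene on the ester; it sets out from 14 and returns at 17. Esterification with 2‑[bis(2,2,2‑trifluoroethoxy)phosphoryl]propanoic acid (DCC, DMAP) would give (3S)‑2‑[3‑methoxy‑4‑methyl‑5‑(triisopropylsilyloxy)phenyl]‑6‑methylhepta‑1,5‑dien‑3‑yl 2‑[bis(2,2,2‑trifluoroethoxy)phosphoryl]propanoate F5, whose two epimers at the phosphonate carbon converge. Still–Gennari olefination with acetaldehyde (KHMDS, 18‑crown‑6, THF, −78 °C) should give the Z‑trisubstituted enoate 17.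

**Step 9.** Radical coupling could take place at the free ortho carbon C2′ instead of the para carbon C6′, which is flanked by the methoxy group and the twisted alkenyl group, and the vinylquinone could be consumed by further oxidation or dimerisation during a slow reaction. The fallback replaces the radical oxidation by a two‑electron one through a ketal; it sets out from 18 and returns at 19. PhI(OAc)2 (2 equiv) in MeOH would give (3S)‑6‑methyl‑2‑(5,6,6‑trimethoxy‑4‑methyl‑3‑oxocyclohexa‑1,4‑dien‑1‑yl)hepta‑1,5‑dien‑3‑yl (2Z)‑2‑methylbut‑2‑enoate F6, the quinone monoketal. Hydrolysis with dilute aqueous oxalic acid at room temperature should release 19.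

## Further compounds

F1 | step 5 | {1‑[3‑methoxy‑4‑methyl‑5‑(triisopropylsilyloxy)phenyl]ethenyl}boronic acid | C=C(B(O)O)c1cc(OC)c(C)c(O[Si](C(C)C)(C(C)C)C(C)C)c1
F2 | step 5 | S‑phenyl 4‑methylpent‑3‑enethioate | CC(C)=CCC(=O)Sc1ccccc1
F3 | step 5 | 2‑[3‑methoxy‑4‑methyl‑5‑(triisopropylsilyloxy)phenyl]‑6‑methylhepta‑1,5‑dien‑3‑one | C=C(c1cc(OC)c(C)c(O[Si](C(C)C)(C(C)C)C(C)C)c1)C(=O)CC=C(C)C
F4 | step 3 | 1‑[3‑methoxy‑4‑methyl‑5‑(triisopropylsilyloxy)phenyl]ethenylboronic acid MIDA ester | C=C([B-]12OC(=O)C[N+]1(C)CC(=O)O2)c1cc(OC)c(C)c(O[Si](C(C)C)(C(C)C)C(C)C)c1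
F5 | step 7 | (3S)‑2‑[3‑methoxy‑4‑methyl‑5‑(triisopropylsilyloxy)phenyl]‑6‑methylhepta‑1,5‑dien‑3‑yl 2‑[bis(2,2,2‑trifluoroethoxy)phosphoryl]propanoate (both epimers at the phosphonate carbon) | C=C(c1cc(OC)c(C)c(O[Si](C(C)C)(C(C)C)C(C)C)c1)[C@H](CC=C(C)C)OC(=O)C(C)P(=O)(OCC(F)(F)F)OCC(F)(F)F
F6 | step 9 | (3S)‑6‑methyl‑2‑(5,6,6‑trimethoxy‑4‑methyl‑3‑oxocyclohexa‑1,4‑dien‑1‑yl)hepta‑1,5‑dien‑3‑yl (2Z)‑2‑methylbut‑2‑enoate | C=C(C1=CC(=O)C(C)=C(OC)C1(OC)OC)[C@H](CC=C(C)C)OC(=O)/C(C)=C\C
A1 | alternative 1 | [3‑(1‑bromoethenyl)‑5‑methoxy‑2‑methylphenoxy]triisopropylsilane | C=C(Br)c1cc(OC)c(C)c(O[Si](C(C)C)(C(C)C)C(C)C)c1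
A2 | alternative 1 | 4‑methylpent‑3‑enal | CC(C)=CCC=O
A3 | alternative 2 | (3S)‑6‑methylhept‑5‑en‑1‑yn‑3‑ol | C#C[C@H](CC=C(C)C)O
A4 | alternative 2 | 6‑methyl‑1‑(trimethylsilyl)hept‑5‑en‑1‑yn‑3‑one | C[Si](C)(C)C#CC(=O)CC=C(C)C
A5 | alternative 3 | triisopropyl{3‑methoxy‑2‑methyl‑5‑[3‑(2‑methylbut‑3‑en‑2‑yloxy)prop‑1‑en‑2‑yl]phenoxy}silane | C=C(COC(C)(C)C=C)c1cc(OC)c(C)c(O[Si](C(C)C)(C(C)C)C(C)C)c1
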